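- Which of the two recipes ends with more target, and does the gap pass the margin?

| setting | south-east | north-west | north-east | west | Monday's | Friday's |
|---|---|---|---|---|---|---|
| substrate | 2.5 M | 2.5 M | 2.5 M | 2.5 M | 2.5 M | 2.5 M |
| coupling partner | 0.70 equiv | 0.70 equiv | 0.70 equiv | 0.70 equiv | 0.700 equiv | 0.700 equiv |
| free catalyst | 0.47 mol% | 0.93 mol% | 1.8 mol% | 1.9 mol% | 0.5 mol% | 1.9 mol% |
| added ligand | 28 mM | 28 mM | 28 mM | 17 mM | 8.0 mM | 28 mM |
| temperature | −15 °C | 0 °C | −15 °C | 0 °C | 0 °C | 0 °C |
| remark | run made earlier | run made earlier | run made earlier | run made earlier |  |  |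
| time |  |  |  |  | 2.0 min | 6.0 min |

| run | time / min | target / % |
|---|---|---|
| south-east | 0.500 | 13.2 |
| south-east | 0.833 | 19.6 |
| south-east | 2.00 | 33.8 |
| south-east | 3.00 | 40.2 |
| south-east | 6.00 | 48.0 |
| north-west | 0.667 | 32.1 |
| north-west | 1.33 | 41.7 |
| north-west | 2.00 | 45.2 |
| north-west | 2.50 | 46.5 |
| north-west | 3.00 | 47.4 |
| north-east | 0.500 | 12.4 |
| north-east | 2.00 | 30.8 |
| north-east | 3.00 | 35.7 |
| north-east | 4.00 | 38.7 |
| north-east | 6.00 | 42.5 |
| west | 0.250 | 17.3 |
| west | 0.833 | 33.7 |
| west | 1.33 | 39.7 |
| west | 2.00 | 42.9 |
| west | 3.00 | 46.2 |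

(scatter of a reading: 0.3 percentage points)

* the flask that ends with the higher amount of target, in percent of the substrate charged, or "neither" when 2 percentage points or less lies between them (Monday's / Friday's / neither)
* final target, as a percentage of the substrate charged, in Monday's
* final target, as a percentage of the substrate charged, in Friday's

- reactions considered so far: substrate + coupling partner <-> target; substrate + coupling partner <-> isomer of the product; target + free catalyst <-> isomer of the product + free catalyst; free catalyst -> spent catalyst; free catalyst + added ligand <-> idle complex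

- Early target takes little notice of catalyst: at −15 °C and 0.500 min, the south-east run with 0.47 mol% reads 13.2%, and the north-east run with 1.8 mol% reads less, 12.4%. The rate worth comparing is therefore the making of target now against its making later.
- The north-west run gains 32.1% in its first 0.667 min, but only 0.9 percentage points between 2.50 min and 3.00 min, so its reading of the rate has dropped 26.7-fold.
- The coupling partner, at 0.70 equiv, is the limiting reagent. The north-west run's last reading over that charge gives 0.677, the stall share: target per equivalent of limiting reagent charged, read where a run has slowed that far.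
- Objection: target stands below the partner charge, and isomer of the product is unread, so the cause of the stall stays open. The share is therefore a reading of that one run, and carrying it to the two flasks is an assumption that their catalyst and time have to pass.
- Objection: free catalyst drains target, and the north-east run ends 5.5 points below the south-east run. At 0 °C, however, the west run, with twice the north-west catalyst and less added ligand, trails by 2.3 points at 2.00 min and by less, 1.2 points, at 3.00 min. Friday's, with 6.0 min, is therefore put at the share: 47.4%.
- Objection: Monday's stops early. The north-west run reads 45.2% at 2.00 min, but Monday's has about half its catalyst, so Monday's is put midway to the stall, at 46.3%. This reckoning's gap of 1.1 points is inside the margin.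
- The forecast says neither, with 46% (44.5% to 47.5%) for Monday's and 47% (44% to 50%) for Friday's, on the ground that “Free catalyst then drains target.”

    substrate + coupling partner ⇌ target (K = 4.00 M⁻¹, k = 0.0100 M⁻¹ s⁻¹, Ea = 46.0 kJ mol⁻¹, ΔH = −20.0 kJ mol⁻¹)
    substrate + coupling partner ⇌ isomer of the product (K = 1.20 M⁻¹, k = 3.70 × 10⁻⁴ M⁻¹ s⁻¹, Ea = 75.0 kJ mol⁻¹, ΔH = −28.0 kJ mol⁻¹)
    target + free catalyst ⇌ isomer of the product + free catalyst, rate k3*[free catalyst]*[target] forward; the back reaction follows from the equilibrium constant (k = 0.690 M⁻¹ s⁻¹, Ea = 56.0 kJ mol⁻¹)
    free catalyst → spent catalyst (k = 0.0310 s⁻¹, Ea = 69.0 kJ mol⁻¹)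
    free catalyst + added ligand ⇌ idle complex, settled at all times (K = 38.0 M⁻¹, ΔH = −24.0 kJ mol⁻¹)
    (constants at 0 °C)

- Monday's gives 47.0% and Friday's 46.8%, so the answer is neither, with 0.671 and 0.669 of target per equivalent of partner at their stopping times; Monday's is cut off while its target is still rising, to 49.1% at 20.0 min. Monday's ends at 2.00 min with 6.45% isomer of the product and 94.6% of its catalyst spent, while Friday's has 2.36% of its catalyst free at 3.00 min and ends with 11.7% isomer and 16% of its partner left. Friday's neighbour with 1.20 equiv has substrate as the smaller charge, so the share puts it at 67.7%, and it ends at 65.6%.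

The runs stem from a simulated flask on assumed constants; the scatter is artificial.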